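**Plan**
- Retrosynthetic cuts, in order: the C3 ester with the N‑sulfonyl and O‑silyl groups; then C5–C1' (side chain joined to a C5 enol triflate); then, in one operation, C6–C7, C4a–C8a and N1–C8a; last, the acyclic chain back to ethyl crotonate.
- Enabling feature: C8a carries N and lies 1,3 to C5 through C4a and 1,5 to C5 through C6–C7–C8. With C5 as a carbonyl (the carbon that later takes the side chain), ring B is the union of a C4a–C5–C6 β‑keto ester with the C7–C8–C8a unit of acrolein, and the N–C2–C3–C4 tether on C4a closes ring A onto C8a.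
- Forward: aminohydroxylation, chain extension, then one pot builds ring B and ring A; the C6 ester (activating group) is removed, the C5 ketone becomes the coupling handle, then hydrogenation, acylation and removal of the sulfonyl group.
- Stereochemistry: C2 and C3 from asymmetric aminohydroxylation; C8a and C4a under control of C2 in the key step; C5 by hydrogenation on the convex face; C5' from (R)‑2‑propyloxirane.

Key step: step 6

Assumption: (R)‑2‑propyloxirane (17) and (2E,4E)‑octa‑2,4‑dienoic acid (23) are taken as catalogue compounds.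

**Step 1**
Reactants: 1 ethyl (E)-but-2-enoate; 2 2-methylpropane-2-sulfonamide
Product: 4 ethyl (2S,3R)-3-[(tert-butylsulfonyl)amino]-2-hydroxybutanoate, via sodium N-chlorosulfonamide salt 3 (not isolated)
Conditions: 2, tBuOCl, NaOH, nPrOH/H2O (1:1), rt; then (DHQD)2PHAL (5 mol %), K2OsO2(OH)4 (4 mol %), 1, rt
Reagents that add atoms: water, O; tert-butyl hypochlorite, CC(C)(C)OCl, and sodium hydroxide, [Na+].[OH-] (these give Cl and Na to intermediate 3 only)
Why: Sharpless asymmetric aminohydroxylation adds N and O syn across the E‑alkene with N at the β‑carbon, and the (DHQD)2PHAL ligand should select the face giving the (2S,3R) isomer, so the later C2 and C3 centres arise together, cis, with the sulfonyl group the key step needs already on nitrogen.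

**Step 2**
Reactants: 4 ethyl (2S,3R)-3-[(tert-butylsulfonyl)amino]-2-hydroxybutanoate
Product: 5 ethyl (2S,3R)-2-(benzyloxy)-3-[(tert-butylsulfonyl)amino]butanoate
Conditions: BnOC(=NH)CCl3, TfOH (5 mol %), CH2Cl2/cyclohexane, 0 °C → rt
Reagents that add atoms: benzyl 2,2,2-trichloroacetimidate, N=C(OCc1ccccc1)C(Cl)(Cl)Cl
Why: Acid‑catalysed trichloroacetimidate benzylation etherifies the hydroxyl without base, so the α‑stereocentre and the acidic N–H are untouched, and the benzyl ether tolerates the later bases and TFA until it leaves in step 12.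

**Step 3**
Reactants: 5 ethyl (2S,3R)-2-(benzyloxy)-3-[(tert-butylsulfonyl)amino]butanoate
Product: 7 ethyl (2E,4R,5R)-4-(benzyloxy)-5-[(tert-butylsulfonyl)amino]hex-2-enoate, via aldehyde 6 (not isolated)
Conditions: iBu2AlH (2.2 equiv), CH2Cl2, −78 °C; then Ph3P=CHCO2Et, −78 °C → rt
Reagents that add atoms: ethyl (triphenylphosphoranylidene)acetate, CCOC(=O)C=P(c1ccccc1)(c1ccccc1)c1ccccc1
Why: Half‑reduction of the ester and Wittig olefination in the same flask avoid handling the epimerisable α‑alkoxy aldehyde, and the alkene geometry does not matter because it is reduced next.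

**Step 4**
Reactants: 7 ethyl (2E,4R,5R)-4-(benzyloxy)-5-[(tert-butylsulfonyl)amino]hex-2-enoate
Product: 8 ethyl (4R,5R)-4-(benzyloxy)-5-[(tert-butylsulfonyl)amino]hexanoate
Conditions: H2 (1 atm), Pd/C (5 mol %), Ph2S (1 mol %), EtOAc, rt
Reagents that add atoms: none
Why: Hydrogenation over sulfide‑poisoned Pd/C saturates the conjugated alkene without cleaving the benzyl ether.

**Step 5**
Reactants: 8 ethyl (4R,5R)-4-(benzyloxy)-5-[(tert-butylsulfonyl)amino]hexanoate
Product: 9 tert-butyl (6R,7R)-6-(benzyloxy)-7-[(tert-butylsulfonyl)amino]-3-oxooctanoate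
Conditions: tBuOAc, LiN(iPr)2 (3.5 equiv), THF, −78 °C; then 8, −78 → −20 °C
Reagents that add atoms: tert-butyl acetate, CC(=O)OC(C)(C)C
Why: Crossed Claisen condensation in which the first equivalent of enolate deprotonates N–H and further enolate acylates on the ethyl ester (directly or through the transient N‑sulfonyl lactam, which is opened at its carbonyl), giving the β‑keto ester whose C2 (future C6) is the only strongly acidic carbon.

**Step 6**
Reactants: 9 tert-butyl (6R,7R)-6-(benzyloxy)-7-[(tert-butylsulfonyl)amino]-3-oxooctanoate; 10 acrolein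
Product: 13 tert-butyl (2R,3R,4aR,8aR)-3-(benzyloxy)-1-(tert-butylsulfonyl)-5-hydroxy-2-methyl-1,2,3,4,4a,7,8,8a-octahydroquinoline-6-carboxylate (cis-fused; enol form), via keto aldehyde 11 (not isolated), via cyclohexenone 12 (not isolated)
Conditions: 10 (1.1 equiv), Et3N (10 mol %), toluene, 0 °C; then LiOH·H2O (1.0 equiv), iPrOH/H2O, 0 °C → rt
Reagents that add atoms: none
Why: The β‑keto ester carbon C6 adds to acrolein (Michael, C6–C7), the ketone then enolises toward C4a and condenses with the aldehyde carbon C8a (aldol condensation, C4a–C8a, ring B closed 6‑(enolendo)‑exo‑trig), and the sulfonamide anion adds to C8a of cyclohexenone 12 (aza‑Michael, ring A closed 6‑endo‑trig). The closest known reaction type is the one‑pot Robinson annulation/intramolecular aza‑Michael cascade of sulfonamide‑tethered β‑keto esters with enals, which gives cis‑5‑oxodecahydroquinolines. C8a is controlled by C2: in the chair‑like transition state the ring‑locked enone keeps C8 equatorial, and 1,3‑allylic strain with the N‑sulfonyl group then allows only an axial C2 methyl (C3 benzyloxy equatorial), which puts H8a trans to H2. C4a is set when the enolate left by the aza‑Michael step is protonated anti to the new axial C8a–N bond, which should give the cis ring fusion. The step needs C6 to react before C4a, which the ester secures by making C6 the only acidic carbon at the start; it also needs the two new centres to stay as formed, which is secured because the product rests as the β‑keto ester enolate, whose C4a–H is not acidic, so retro‑aza‑Michael equilibration is shut off.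

**Step 7**
Reactants: 13 tert-butyl (2R,3R,4aR,8aR)-3-(benzyloxy)-1-(tert-butylsulfonyl)-5-hydroxy-2-methyl-1,2,3,4,4a,7,8,8a-octahydroquinoline-6-carboxylate
Product: 15 (2R,3R,4aR,8aR)-3-(benzyloxy)-1-(tert-butylsulfonyl)-2-methyloctahydroquinolin-5(1H)-one (cis-fused), via keto acid 14 (not isolated)
Conditions: TFA/CH2Cl2 (1:2), 0 °C → rt; concentrate; toluene, 60 °C
Reagents that add atoms: none
Why: Acidolysis of the tert‑butyl ester and decarboxylation of the β‑keto acid remove the activating group at C6, while the tert‑butylsulfonyl group needs a much stronger acid and the short, mild treatment should leave the cis ring fusion in place.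

**Step 8**
Reactants: 15 (2R,3R,4aR,8aR)-3-(benzyloxy)-1-(tert-butylsulfonyl)-2-methyloctahydroquinolin-5(1H)-one
Product: 16 (2R,3R,4aR,8aR)-3-(benzyloxy)-1-(tert-butylsulfonyl)-2-methyl-1,2,3,4,4a,7,8,8a-octahydroquinolin-5-yl trifluoromethanesulfonate
Conditions: KN(SiMe3)2 (1.1 equiv), THF, −78 °C; PhNTf2, −78 → −20 °C
Reagents that add atoms: N-phenylbis(trifluoromethanesulfonimide), O=S(=O)(N(c1ccccc1)S(=O)(=O)C(F)(F)F)C(F)(F)F
Why: Kinetic deprotonation with a bulky amide base takes the unhindered C6 methylene and not the ring‑fusion C4a–H, and O‑triflation of that enolate fixes the C5=C6 double bond as the coupling handle.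

**Step 9**
Reactants: 17 (R)-2-propyloxirane
Product: 18 (R)-oct-7-en-4-ol
Conditions: allylMgBr, CuI (10 mol %), THF, −30 → 0 °C
Reagents that add atoms: allylmagnesium bromide, C=CC[Mg]Br
Why: Copper‑catalysed opening of the terminal epoxide by the allyl Grignard reagent at its CH2 carbon leaves the carbinol stereocentre (future C5') unchanged.

**Step 10**
Reactants: 18 (R)-oct-7-en-4-ol
Product: 19 (R)-tert-butyldimethyl(oct-7-en-4-yloxy)silane
Conditions: TBSCl, imidazole, DMF, rt
Reagents that add atoms: tert-butyldimethylsilyl chloride, CC(C)(C)[Si](C)(C)Cl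
Why: Standard silylation, which keeps the side‑chain hydroxyl distinct from the C3 hydroxyl until the ester is in place.

**Step 11**
Reactants: 19 (R)-tert-butyldimethyl(oct-7-en-4-yloxy)silane; 16 (2R,3R,4aR,8aR)-3-(benzyloxy)-1-(tert-butylsulfonyl)-2-methyl-1,2,3,4,4a,7,8,8a-octahydroquinolin-5-yl trifluoromethanesulfonate
Product: 21 (2R,3R,4aS,8aR)-3-(benzyloxy)-5-[(5R)-5-{[tert-butyl(dimethyl)silyl]oxy}octyl]-1-(tert-butylsulfonyl)-2-methyl-1,2,3,4,4a,7,8,8a-octahydroquinoline, via alkylborane 20 (not isolated)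
Conditions: 19, 9-BBN (0.5 M in THF), rt; then 16, Pd(dppf)Cl2 (5 mol %), AsPh3 (10 mol %), Cs2CO3, DMF/H2O, rt → 50 °C
Reagents that add atoms: 9-borabicyclo[3.3.1]nonane, B1C2CCCC1CCC2 (its boron and ring stay in intermediate 20 only)
Why: Anti‑Markovnikov hydroboration of the terminal alkene and B‑alkyl Suzuki–Miyaura coupling with the enol triflate join C1' to C5 without touching any stereocentre.

**Step 12**
Reactants: 21 (2R,3R,4aS,8aR)-3-(benzyloxy)-5-[(5R)-5-{[tert-butyl(dimethyl)silyl]oxy}octyl]-1-(tert-butylsulfonyl)-2-methyl-1,2,3,4,4a,7,8,8a-octahydroquinoline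
Product: 22 (2R,3R,4aS,5S,8aR)-5-[(5R)-5-{[tert-butyl(dimethyl)silyl]oxy}octyl]-1-(tert-butylsulfonyl)-2-methyldecahydroquinolin-3-ol
Conditions: H2 (10 bar), Pd(OH)2/C, EtOAc, rt
Reagents that add atoms: none
Why: Heterogeneous hydrogenation should add H2 to C5=C6 from the face that carries H4a and H8a, because the other face of ring B is covered by C4 and the sulfonylated nitrogen (one of them necessarily pseudo‑axial), which sets C5 with the side chain cis to C4 and N; the benzyl ether is hydrogenolysed in the same operation.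

**Step 13**
Reactants: 22 (2R,3R,4aS,5S,8aR)-5-[(5R)-5-{[tert-butyl(dimethyl)silyl]oxy}octyl]-1-(tert-butylsulfonyl)-2-methyldecahydroquinolin-3-ol; 23 (2E,4E)-octa-2,4-dienoic acid
Product: 25 (2R,3R,4aS,5S,8aR)-5-[(5R)-5-{[tert-butyl(dimethyl)silyl]oxy}octyl]-1-(tert-butylsulfonyl)-2-methyldecahydroquinolin-3-yl (2E,4E)-octa-2,4-dienoate, via mixed anhydride 24 (not isolated)
Conditions: 23, 2,4,6-Cl3C6H2COCl, Et3N, THF, rt; then 22, DMAP, toluene, rt → 40 °C
Reagents that add atoms: 2,4,6-trichlorobenzoyl chloride, O=C(Cl)c1c(Cl)cc(Cl)cc1Cl (its aroyl group stays in intermediate 24 only)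
Why: Yamaguchi esterification acylates the only free hydroxyl (C3) with retention and without isomerising the diene.

**Step 14**
Reactants: 25 (2R,3R,4aS,5S,8aR)-5-[(5R)-5-{[tert-butyl(dimethyl)silyl]oxy}octyl]-1-(tert-butylsulfonyl)-2-methyldecahydroquinolin-3-yl (2E,4E)-octa-2,4-dienoate
Product: 26 (2R,3R,4aS,5S,8aR)-5-[(5R)-5-hydroxyoctyl]-2-methyldecahydroquinolin-3-yl (2E,4E)-octa-2,4-dienoate (target)
Conditions: TfOH (0.1 M), anisole, CH2Cl2, 0 °C; then aq. NaHCO3
Reagents that add atoms: none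
Why: Acidolysis of the N–SO2–tBu group (tert‑butyl cation trapped by anisole, then loss of SO2) and of the silyl ether under a non‑nucleophilic acid should leave the ester and diene intact, and the amine stays protonated until work‑up so that O‑to‑N acyl transfer is not favoured.

**Compound list**
1 | ethyl (E)-but-2-enoate | C/C=C/C(=O)OCC | starting material
2 | 2-methylpropane-2-sulfonamide | CC(C)(C)S(N)(=O)=O | starting material
3 | sodium chloro(tert-butylsulfonyl)azanide | CC(C)(C)S(=O)(=O)[N-]Cl.[Na+] | intermediate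
4 | ethyl (2S,3R)-3-[(tert-butylsulfonyl)amino]-2-hydroxybutanoate | CCOC(=O)[C@@H](O)[C@@H](C)NS(=O)(=O)C(C)(C)C | intermediate
5 | ethyl (2S,3R)-2-(benzyloxy)-3-[(tert-butylsulfonyl)amino]butanoate | CCOC(=O)[C@@H](OCc1ccccc1)[C@@H](C)NS(=O)(=O)C(C)(C)C | intermediate
6 | (2S,3R)-2-(benzyloxy)-3-[(tert-butylsulfonyl)amino]butanal | O=C[C@@H](OCc1ccccc1)[C@@H](C)NS(=O)(=O)C(C)(C)C | intermediate
7 | ethyl (2E,4R,5R)-4-(benzyloxy)-5-[(tert-butylsulfonyl)amino]hex-2-enoate | CCOC(=O)/C=C/[C@@H](OCc1ccccc1)[C@@H](C)NS(=O)(=O)C(C)(C)C | intermediate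
8 | ethyl (4R,5R)-4-(benzyloxy)-5-[(tert-butylsulfonyl)amino]hexanoate | CCOC(=O)CC[C@@H](OCc1ccccc1)[C@@H](C)NS(=O)(=O)C(C)(C)C | intermediate
9 | tert-butyl (6R,7R)-6-(benzyloxy)-7-[(tert-butylsulfonyl)amino]-3-oxooctanoate | CC(C)(C)OC(=O)CC(=O)CC[C@@H](OCc1ccccc1)[C@@H](C)NS(=O)(=O)C(C)(C)C | intermediate
10 | acrolein (prop-2-enal) | C=CC=O | starting material
11 | tert-butyl (6R,7R)-6-(benzyloxy)-7-[(tert-butylsulfonyl)amino]-3-oxo-2-(3-oxopropyl)octanoate (both C2 epimers) | CC(C)(C)OC(=O)C(CCC=O)C(=O)CC[C@@H](OCc1ccccc1)[C@@H](C)NS(=O)(=O)C(C)(C)C | intermediate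
12 | tert-butyl 3-{(2R,3R)-2-(benzyloxy)-3-[(tert-butylsulfonyl)amino]butyl}-2-oxocyclohex-3-ene-1-carboxylate | CC(C)(C)OC(=O)C1CCC=C(C[C@@H](OCc2ccccc2)[C@@H](C)NS(=O)(=O)C(C)(C)C)C1=O | intermediate
13 | tert-butyl (2R,3R,4aR,8aR)-3-(benzyloxy)-1-(tert-butylsulfonyl)-5-hydroxy-2-methyl-1,2,3,4,4a,7,8,8a-octahydroquinoline-6-carboxylate | c1ccccc1CO[C@@H]1C[C@H]2C(O)=C(C(=O)OC(C)(C)C)CC[C@H]2N(S(=O)(=O)C(C)(C)C)[C@@H]1C | intermediate
14 | (2R,3R,4aR,8aR)-3-(benzyloxy)-1-(tert-butylsulfonyl)-5-hydroxy-2-methyl-1,2,3,4,4a,7,8,8a-octahydroquinoline-6-carboxylic acid | c1ccccc1CO[C@@H]1C[C@H]2C(O)=C(C(=O)O)CC[C@H]2N(S(=O)(=O)C(C)(C)C)[C@@H]1C | intermediate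
15 | (2R,3R,4aR,8aR)-3-(benzyloxy)-1-(tert-butylsulfonyl)-2-methyloctahydroquinolin-5(1H)-one | c1ccccc1CO[C@@H]1C[C@H]2C(=O)CCC[C@H]2N(S(=O)(=O)C(C)(C)C)[C@@H]1C | intermediate
16 | (2R,3R,4aR,8aR)-3-(benzyloxy)-1-(tert-butylsulfonyl)-2-methyl-1,2,3,4,4a,7,8,8a-octahydroquinolin-5-yl trifluoromethanesulfonate | c1ccccc1CO[C@@H]1C[C@H]2C(OS(=O)(=O)C(F)(F)F)=CCC[C@H]2N(S(=O)(=O)C(C)(C)C)[C@@H]1C | intermediate
17 | (R)-2-propyloxirane | CCC[C@@H]1CO1 | starting material
18 | (R)-oct-7-en-4-ol | C=CCC[C@H](O)CCC | intermediate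
19 | (R)-tert-butyldimethyl(oct-7-en-4-yloxy)silane | C=CCC[C@H](O[Si](C)(C)C(C)(C)C)CCC | intermediate
20 | 9-[(5R)-5-{[tert-butyl(dimethyl)silyl]oxy}octyl]-9-borabicyclo[3.3.1]nonane | B1(C2CCCC1CCC2)CCCC[C@H](O[Si](C)(C)C(C)(C)C)CCC | intermediate
21 | (2R,3R,4aS,8aR)-3-(benzyloxy)-5-[(5R)-5-{[tert-butyl(dimethyl)silyl]oxy}octyl]-1-(tert-butylsulfonyl)-2-methyl-1,2,3,4,4a,7,8,8a-octahydroquinoline | c1ccccc1CO[C@@H]1C[C@H]2C(CCCC[C@H](O[Si](C)(C)C(C)(C)C)CCC)=CCC[C@H]2N(S(=O)(=O)C(C)(C)C)[C@@H]1C | intermediate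
22 | (2R,3R,4aS,5S,8aR)-5-[(5R)-5-{[tert-butyl(dimethyl)silyl]oxy}octyl]-1-(tert-butylsulfonyl)-2-methyldecahydroquinolin-3-ol | O[C@@H]1C[C@H]2[C@@H](CCCC[C@H](O[Si](C)(C)C(C)(C)C)CCC)CCC[C@H]2N(S(=O)(=O)C(C)(C)C)[C@@H]1C | intermediate
23 | (2E,4E)-octa-2,4-dienoic acid | CCC/C=C/C=C/C(=O)O | starting material
24 | (2E,4E)-octa-2,4-dienoic 2,4,6-trichlorobenzoic anhydride | CCC/C=C/C=C/C(=O)OC(=O)c1c(Cl)cc(Cl)cc1Cl | intermediate
25 | (2R,3R,4aS,5S,8aR)-5-[(5R)-5-{[tert-butyl(dimethyl)silyl]oxy}octyl]-1-(tert-butylsulfonyl)-2-methyldecahydroquinolin-3-yl (2E,4E)-octa-2,4-dienoate | CCC/C=C/C=C/C(=O)O[C@@H]1C[C@H]2[C@@H](CCCC[C@H](O[Si](C)(C)C(C)(C)C)CCC)CCC[C@H]2N(S(=O)(=O)C(C)(C)C)[C@@H]1C | intermediate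
26 | (2R,3R,4aS,5S,8aR)-5-[(5R)-5-hydroxyoctyl]-2-methyldecahydroquinolin-3-yl (2E,4E)-octa-2,4-dienoate | CCC/C=C/C=C/C(=O)O[C@@H]1C[C@H]2[C@@H](CCCC[C@H](O)CCC)CCC[C@H]2N[C@@H]1C | target

**Step count and risks**
Total: 14 steps. Longest linear sequence: 12 steps (steps 1–8 and 11–14).

Step 6. The aza‑Michael closure may lose facial control at C8a if it equilibrates before the product is locked as its enolate, the ring fusion may drift toward trans, or acrolein may oligomerise under hydroxide. The fallback separates the two ring closures and puts ring A under catalyst control. From 9 and 10 the annulation is run with a secondary amine salt (pyrrolidine/AcOH) so that it stops at cyclohexenone 12, which is isolated. TFA then removes the ester to give N-[(2R,3R)-3-(benzyloxy)-4-(6-oxocyclohex-1-en-1-yl)butan-2-yl]-2-methylpropane-2-sulfonamide F1. Ring A is closed by iminium activation of the enone with the matched cinchona‑derived primary amine (9‑amino‑9‑deoxy‑epi‑quinine or its quinidine analogue, with TFA), which should deliver ketone 15, where the route is rejoined.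

Step 12. Hydrogen may add with poor facial selectivity, or the double bond may migrate toward C4a on the palladium surface and erode the ring fusion. The fallback replaces steric control by hydroxyl direction. From 21 the benzyl ether is removed without hydrogen (BCl3, C6HMe5, CH2Cl2, −78 °C) to give (2R,3R,4aS,8aR)-5-[(5R)-5-{[tert-butyl(dimethyl)silyl]oxy}octyl]-1-(tert-butylsulfonyl)-2-methyl-1,2,3,4,4a,7,8,8a-octahydroquinolin-3-ol F2. Its hydroxyl lies on the same face as H4a and H8a, and a cationic iridium catalyst bound to it ([Ir(cod)(PCy3)(py)]PF6, H2, CH2Cl2) should deliver hydrogen to that face without alkene migration, giving 22.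

Step 14. The strong acid may add anisole to, or otherwise damage, the protonated dienoate, or cleavage of the hindered sulfonamide may be incomplete. The fallback removes the sulfonyl group before the ester is made and finishes through an N‑Boc endgame.
- From 22, TfOH/anisole gives (2R,3R,4aS,5S,8aR)-5-[(5R)-5-hydroxyoctyl]-2-methyldecahydroquinolin-3-ol F3.
- Boc2O gives tert-butyl (2R,3R,4aS,5S,8aR)-3-hydroxy-5-[(5R)-5-hydroxyoctyl]-2-methyloctahydroquinoline-1(2H)-carboxylate F4.
- TBSCl/imidazole at 0 °C should silylate the unhindered side‑chain hydroxyl in preference to the ring hydroxyl flanked by N‑Boc and the C2 methyl, giving tert-butyl (2R,3R,4aS,5S,8aR)-5-[(5R)-5-{[tert-butyl(dimethyl)silyl]oxy}octyl]-3-hydroxy-2-methyloctahydroquinoline-1(2H)-carboxylate F5.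
- Yamaguchi esterification with 23 gives tert-butyl (2R,3R,4aS,5S,8aR)-5-[(5R)-5-{[tert-butyl(dimethyl)silyl]oxy}octyl]-2-methyl-3-{[(2E,4E)-octa-2,4-dienoyl]oxy}octahydroquinoline-1(2H)-carboxylate F6.
- Wet TFA in CH2Cl2 removes the carbamate and the silyl ether to give 26.

**Further compounds**
F1 | step 6 | N-[(2R,3R)-3-(benzyloxy)-4-(6-oxocyclohex-1-en-1-yl)butan-2-yl]-2-methylpropane-2-sulfonamide | O=C1CCCC=C1C[C@@H](OCc1ccccc1)[C@@H](C)NS(=O)(=O)C(C)(C)C
F2 | step 12 | (2R,3R,4aS,8aR)-5-[(5R)-5-{[tert-butyl(dimethyl)silyl]oxy}octyl]-1-(tert-butylsulfonyl)-2-methyl-1,2,3,4,4a,7,8,8a-octahydroquinolin-3-ol | O[C@@H]1C[C@H]2C(CCCC[C@H](O[Si](C)(C)C(C)(C)C)CCC)=CCC[C@H]2N(S(=O)(=O)C(C)(C)C)[C@@H]1C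
F3 | step 14 | (2R,3R,4aS,5S,8aR)-5-[(5R)-5-hydroxyoctyl]-2-methyldecahydroquinolin-3-ol | O[C@@H]1C[C@H]2[C@@H](CCCC[C@H](O)CCC)CCC[C@H]2N[C@@H]1C
F4 | step 14 | tert-butyl (2R,3R,4aS,5S,8aR)-3-hydroxy-5-[(5R)-5-hydroxyoctyl]-2-methyloctahydroquinoline-1(2H)-carboxylate | O[C@@H]1C[C@H]2[C@@H](CCCC[C@H](O)CCC)CCC[C@H]2N(C(=O)OC(C)(C)C)[C@@H]1C
F5 | step 14 | tert-butyl (2R,3R,4aS,5S,8aR)-5-[(5R)-5-{[tert-butyl(dimethyl)silyl]oxy}octyl]-3-hydroxy-2-methyloctahydroquinoline-1(2H)-carboxylate | O[C@@H]1C[C@H]2[C@@H](CCCC[C@H](O[Si](C)(C)C(C)(C)C)CCC)CCC[C@H]2N(C(=O)OC(C)(C)C)[C@@H]1C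
F6 | step 14 | tert-butyl (2R,3R,4aS,5S,8aR)-5-[(5R)-5-{[tert-butyl(dimethyl)silyl]oxy}octyl]-2-methyl-3-{[(2E,4E)-octa-2,4-dienoyl]oxy}octahydroquinoline-1(2H)-carboxylate | CCC/C=C/C=C/C(=O)O[C@@H]1C[C@H]2[C@@H](CCCC[C@H](O[Si](C)(C)C(C)(C)C)CCC)CCC[C@H]2N(C(=O)OC(C)(C)C)[C@@H]1C
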